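**Retrosynthetic overview**
1. Target 20 ⇒ diene 15 + acid 18: the last step makes the C5–O (ester) and C6–OH bonds by anti-1,2-hydroxy-acyloxylation of the ring alkene, through α-vinyl epoxide 19.
2. Diene 15 ⇒ enone 14 (Wittig) ⇒ keto acetate 12 (regioselective desaturation); the C2–OAc bond comes from 2β-alcohol 11 by Mitsunobu inversion.
3. Five-membered ring (formed second): C1–C2 bond and Z-ethylidene by nickel-catalysed alkylative cyclization of ynal 10 with Me2Zn.
4. Ynal 10 ⇒ (S)-cryptone 4 by conjugate alkynylation (C7a), enolate allylation (C3a) and ozonolysis; the all-trans array is relayed from the C7 isopropyl centre.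
5. Six-membered ring (formed first): organocatalytic Michael addition/aldol condensation of isovaleraldehyde and methyl vinyl ketone; acid 18 from ethyl pent-2-ynoate by syn-carbocupration.

Assumption: the hydrindane is numbered as octahydro-1H-indene (C1 ethylidene, C2 OAc, C3a/C7a ring fusion, C4 methylidene, C5 ester, C6 OH, C7 isopropyl); α is the face of the C7 isopropyl and C2 acetoxy groups (H-7a α, H-3a β); catalyst antipodes are chosen from the usual enamine-shielding and side-on-approach models.

**Route**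

Step 1
Reactants: 1 isovaleraldehyde (3-methylbutanal); 2 methyl vinyl ketone (but-3-en-2-one)
Product: 4 (S)-cryptone [(4S)-4-(propan-2-yl)cyclohex-2-en-1-one], via keto aldehyde 3 (not isolated)
Conditions: (S)-2-[methoxy(diphenyl)methyl]pyrrolidine (5 mol %), ethyl 3,4-dihydroxybenzoate (20 mol %), neat, 4 °C; then LiOH, i-PrOH, rt
Reagents that add atoms: none
Why: Enamine-catalysed Michael addition (the diarylmethyl group shields one enamine face and gives the (S)-α-isopropyl aldehyde) followed by intramolecular aldol condensation (Robinson-type annulation) sets the future C7 stereocentre and closes the six-membered ring.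

Step 2
Reactants: 4 (S)-cryptone
Product: 5 trimethyl({(3S,4S)-4-(propan-2-yl)-3-[(trimethylsilyl)ethynyl]cyclohex-1-en-1-yl}oxy)silane
Conditions: Me3SiC≡CH, n-BuLi, THF, −78 °C; ZnBr2, 0 °C; then 4, Me3SiOTf, Et2O–THF, −40 °C
Reagents that add atoms: (trimethylsilyl)acetylene, C#C[Si](C)(C)C; trimethylsilyl trifluoromethanesulfonate, C[Si](C)(C)OS(=O)(=O)C(F)(F)F
Why: Silyl-triflate-promoted conjugate addition of an alkynylzinc halide occurs anti to the C4 isopropyl group (3,4-trans, sets the future C7a) and the enolate is captured as a regiodefined silyl enol ether.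

Step 3
Reactants: 5 silyl enol ether
Product: 8 (2R,3S,4S)-3-ethynyl-4-(propan-2-yl)-2-(prop-2-en-1-yl)cyclohexan-1-one, via lithium enolate 6 (not isolated), via silylalkynyl ketone 7 (not isolated)
Conditions: MeLi, THF, 0 °C; allyl bromide, −78 → 0 °C; then K2CO3, MeOH, rt
Reagents that add atoms: allyl bromide, C=CCBr
Why: Regiospecific lithium enolate generation from the silyl enol ether and enolate C-allylation anti to the neighbouring alkynyl group give the 2,3-trans, all-equatorial ketone (future C3a), which is also the thermodynamic isomer under the carbonate/methanol that removes the C-silyl group.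

Step 4
Reactants: 8 allyl ethynyl ketone
Product: 10 2-[(1R,2S,3S)-2-ethynyl-6-oxo-3-(propan-2-yl)cyclohexyl]acetaldehyde, via ozonide 9 (not isolated)
Conditions: O3, CH2Cl2, −78 °C (stopped when the alkene is consumed); then Me2S, −78 °C → rt
Reagents that add atoms: ozone, [O-][O+]=O
Why: Ozonolysis with reductive work-up cleaves the terminal alkene, which reacts with ozone far faster than the alkyne, and touches no stereocentre.

Step 5
Reactants: 10 keto ynal
Product: 11 (1Z,2R,3aR,7S,7aS)-1-ethylidene-2-hydroxy-7-(propan-2-yl)octahydro-4H-inden-4-one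
Conditions: Ni(cod)2 (10 mol %), Me2Zn (2.5 equiv), THF, 0 °C; then cold 0.5 M HCl
Reagents that add atoms: dimethylzinc, C[Zn]C
Why: Nickel-catalysed alkylative ynal cyclization (Montgomery type): oxidative cyclization at zerovalent nickel gives an oxanickelacyclopentene, and methyl transfer from zinc with reductive elimination puts CH3 where nickel stood, cis to the carbinol carbon (Z-ethylidene), while the metallacycle needs the C–O bond in the plane of the alkyne, which in the trans-fused transition state only the pseudo-equatorial β-oxygen reaches (2β-OH, cis to H-3a).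

Step 6
Reactants: 11 keto alcohol
Product: 12 (1Z,2S,3aR,7S,7aS)-1-ethylidene-4-oxo-7-(propan-2-yl)octahydro-1H-inden-2-yl acetate
Conditions: AcOH, PPh3, DIAD, toluene, 0 °C → rt
Reagents that add atoms: acetic acid, CC(=O)O
Why: Mitsunobu reaction: acetate displaces the oxyphosphonium group by SN2 with inversion at C2, forming the 2α C–O bond and relieving the allylic 1,3-strain between the in-plane oxygen and the cis methyl group.

Step 7
Reactants: 12 keto acetate
Product: 14 (1Z,2S,3aR,7R,7aS)-1-ethylidene-4-oxo-7-(propan-2-yl)-2,3,3a,4,7,7a-hexahydro-1H-inden-2-yl acetate, via silyl enol ether 13 (not isolated)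
Conditions: LiN(i-Pr)2 (1.05 equiv), Me3SiCl (in situ), THF, −78 °C; then IBX·MPO (MPO = 4-methoxypyridine N-oxide), DMSO, rt
Reagents that add atoms: none
Why: Kinetic deprotonation at the C5 methylene (not the ring-fusion methine, and faster than the acetate) with internal silyl quench, then IBX dehydrogenation of the silyl enol ether (Saegusa-type desaturation), gives the C5=C6 enone without equilibrating C3a or C7.

Step 8
Reactants: 14 enone
Product: 15 (1Z,2S,3aR,7R,7aS)-1-ethylidene-4-methylidene-7-(propan-2-yl)-2,3,3a,4,7,7a-hexahydro-1H-inden-2-yl acetate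
Conditions: Ph3PCH3Br, KN(SiMe3)2, THF, 0 °C; then 14, −78 → 0 °C
Reagents that add atoms: methyltriphenylphosphonium bromide, C[P+](c1ccccc1)(c1ccccc1)c1ccccc1.[Br-]
Why: Wittig methylenation: the non-stabilised ylide adds 1,2 to the enone carbonyl at low temperature faster than it enolises the ketone or attacks the acetate, giving the semicyclic 1,3-diene.

Step 9
Reactants: 16 ethyl pent-2-ynoate
Product: 18 (2Z)-3-methylpent-2-enoic acid, via ethyl ester 17 (not isolated)
Conditions: Me2CuLi (from CuI and 2 MeLi), THF, −78 °C; MeOH, −78 °C; then LiOH, H2O, rt; 1 M HCl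
Reagents that add atoms: lithium dimethylcuprate, [Li+].C[Cu-]C; lithium hydroxide, [Li+].[OH-]
Why: Syn-carbocupration of the ynoate (cuprate conjugate addition, protonation of the vinylcopper at −78 °C with retention) puts the new methyl cis to H and therefore the ethyl group cis to the ester (Z), and saponification then frees the acid.

Step 10
Reactants: 15 diene acetate; 18 (2Z)-3-methylpent-2-enoic acid
Product: 20 (1Z,2S,3aR,5S,6S,7S,7aR)-2-(acetyloxy)-1-ethylidene-6-hydroxy-4-methylidene-7-(propan-2-yl)octahydro-1H-inden-5-yl (2Z)-3-methylpent-2-enoate, via vinyl epoxide 19 (not isolated)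
Conditions: (R,R)-(salen)MnCl [salen = N,N'-bis(3,5-di-tert-butylsalicylidene)cyclohexane-1,2-diaminate] (5 mol %), 4-phenylpyridine N-oxide (20 mol %), PhIO (1.1 equiv), CH2Cl2, −20 °C; then 18 (1.5 equiv), −20 → 0 °C
Reagents that add atoms: iodosylbenzene, O=Ic1ccccc1
Why: Proposed new method: a one-flask, catalyst-controlled anti-1,2-hydroxy-acyloxylation of a 1,3-diene in which one (salen)Mn centre works twice — as the oxo-manganese species it transfers oxygen by side-on approach to the cis-disubstituted, conjugated ring alkene (the (R,R)-ligand directs it to the α-face, syn to the isopropyl group, against a weak substrate bias; the 1,1-disubstituted and the isolated trisubstituted alkenes are poor substrates), and as the Lewis-acidic trivalent manganese carboxylate formed on adding 18 it activates vinyl epoxide 19 and relays the carboxylate to the allylic carbon C5 in an SN2, Fürst–Plattner trans-diaxial opening (inversion at C5, retention at C6), so the C5–O ester bond, the free 6α-OH and both stereocentres arise in one operation without protecting groups; the closest known reaction types are the Jacobsen–Katsuki epoxidation of conjugated cis-alkenes and the (salen)metal-carboxylate opening of epoxides by carboxylic acids (also the Prévost–Woodward dioxygenation).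

**Compound list**

1 | isovaleraldehyde (3-methylbutanal) | CC(C)CC=O | starting material
2 | methyl vinyl ketone (but-3-en-2-one) | CC(=O)C=C | starting material
3 | (2S)-5-oxo-2-(propan-2-yl)hexanal | CC(C)[C@@H](C=O)CCC(C)=O | intermediate (not isolated)
4 | (S)-cryptone, (4S)-4-(propan-2-yl)cyclohex-2-en-1-one | CC(C)[C@H]1C=CC(=O)CC1 | intermediate
5 | trimethyl({(3S,4S)-4-(propan-2-yl)-3-[(trimethylsilyl)ethynyl]cyclohex-1-en-1-yl}oxy)silane (alkynyl trans to isopropyl) | C[Si](C)(C)OC1=C[C@@H](C#C[Si](C)(C)C)[C@H](C(C)C)CC1 | intermediate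
6 | lithium (3S,4S)-4-(propan-2-yl)-3-[(trimethylsilyl)ethynyl]cyclohex-1-en-1-olate | [Li]OC1=C[C@@H](C#C[Si](C)(C)C)[C@H](C(C)C)CC1 | intermediate (not isolated)
7 | (2R,3S,4S)-4-(propan-2-yl)-2-(prop-2-en-1-yl)-3-[(trimethylsilyl)ethynyl]cyclohexan-1-one (all-trans) | O=C1[C@H](CC=C)[C@@H](C#C[Si](C)(C)C)[C@H](C(C)C)CC1 | intermediate (not isolated)
8 | (2R,3S,4S)-3-ethynyl-4-(propan-2-yl)-2-(prop-2-en-1-yl)cyclohexan-1-one (all-trans) | O=C1[C@H](CC=C)[C@@H](C#C)[C@H](C(C)C)CC1 | intermediate
9 | (2R,3S,4S)-3-ethynyl-4-(propan-2-yl)-2-[(1,2,4-trioxolan-3-yl)methyl]cyclohexan-1-one (ozonide, both epimers at the trioxolane carbon) | O=C1[C@H](CC2OCOO2)[C@@H](C#C)[C@H](C(C)C)CC1 | intermediate (not isolated)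
10 | 2-[(1R,2S,3S)-2-ethynyl-6-oxo-3-(propan-2-yl)cyclohexyl]acetaldehyde | O=C1[C@H](CC=O)[C@@H](C#C)[C@H](C(C)C)CC1 | intermediate
11 | (1Z,2R,3aR,7S,7aS)-1-ethylidene-2-hydroxy-7-(propan-2-yl)octahydro-4H-inden-4-one (trans-fused, 2β-OH, CH3 of ethylidene cis to C2) | O=C1[C@@H]2C[C@@H](O)/C(=C\C)[C@H]2[C@H](C(C)C)CC1 | intermediate
12 | (1Z,2S,3aR,7S,7aS)-1-ethylidene-4-oxo-7-(propan-2-yl)octahydro-1H-inden-2-yl acetate (2α-OAc) | O=C1[C@@H]2C[C@H](OC(C)=O)/C(=C\C)[C@H]2[C@H](C(C)C)CC1 | intermediate
13 | (1Z,2S,3aR,7S,7aS)-1-ethylidene-7-(propan-2-yl)-4-[(trimethylsilyl)oxy]-2,3,3a,6,7,7a-hexahydro-1H-inden-2-yl acetate (C4=C5 silyl enol ether) | C1=C(O[Si](C)(C)C)[C@@H]2C[C@H](OC(C)=O)/C(=C\C)[C@H]2[C@H](C(C)C)C1 | intermediate (not isolated)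
14 | (1Z,2S,3aR,7R,7aS)-1-ethylidene-4-oxo-7-(propan-2-yl)-2,3,3a,4,7,7a-hexahydro-1H-inden-2-yl acetate (C5=C6 enone) | O=C1[C@@H]2C[C@H](OC(C)=O)/C(=C\C)[C@H]2[C@H](C(C)C)C=C1 | intermediate
15 | (1Z,2S,3aR,7R,7aS)-1-ethylidene-4-methylidene-7-(propan-2-yl)-2,3,3a,4,7,7a-hexahydro-1H-inden-2-yl acetate | C=C1[C@@H]2C[C@H](OC(C)=O)/C(=C\C)[C@H]2[C@H](C(C)C)C=C1 | intermediate
16 | ethyl pent-2-ynoate | CCC#CC(=O)OCC | starting material
17 | ethyl (2Z)-3-methylpent-2-enoate | CCOC(=O)/C=C(/C)CC | intermediate (not isolated)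
18 | (2Z)-3-methylpent-2-enoic acid | OC(=O)/C=C(/C)CC | intermediate
19 | (1Z,2S,3aR,5R,6S,7S,7aR)-5,6-epoxy-1-ethylidene-4-methylidene-7-(propan-2-yl)octahydro-1H-inden-2-yl acetate (oxirane on the α-face, syn to isopropyl) | C=C1[C@@H]2C[C@H](OC(C)=O)/C(=C\C)[C@H]2[C@H](C(C)C)[C@@H]3O[C@@H]31 | intermediate (not isolated)
20 | (1Z,2S,3aR,5S,6S,7S,7aR)-2-(acetyloxy)-1-ethylidene-6-hydroxy-4-methylidene-7-(propan-2-yl)octahydro-1H-inden-5-yl (2Z)-3-methylpent-2-enoate | C=C1[C@@H]2C[C@H](OC(C)=O)/C(=C\C)[C@H]2[C@H](C(C)C)[C@H](O)[C@H]1OC(=O)/C=C(/C)CC | target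

**Step count and risks**

Total step count: 10. Longest linear sequence: 9 (steps 1–8 and 10); step 9 is a one-step side branch.

Step 10 (the new reaction) is the most likely to fail. The α-face is the more hindered one, so catalyst control may be mismatched; opening could also occur SN2′ at the exocyclic CH2, or the epoxide could be hydrolysed. The fallback uses known chemistry, sets out from enone 14 and comes back at 20. Weitz–Scheffer epoxidation (t-BuOOH, DBU, CH2Cl2) anti to the isopropyl group gives the 5β,6β-epoxy ketone F1. Acid-catalysed hydrolysis (cat. HClO4, THF–H2O) opens it at C6, the carbon remote from the carbonyl, in the trans-diaxial sense and gives the 5β,6α-diol ketone F2. Yamaguchi esterification of the less hindered C5 hydroxyl with 18 (2,4,6-trichlorobenzoyl chloride, Et3N, DMAP) gives the keto ester F3. Takai–Lombardo methylenation (Zn, CH2Br2, TiCl4) then gives 20.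

Step 5 is the second risk: the terminal alkyne can oligomerise at nickel, and control at C2 rests on a transition-state argument. The fallback masks the alkyne terminus with silicon; it sets out from silyl enol ether 5 and comes back at 11. Alkylation as in step 3 without the carbonate treatment lets silylalkynyl ketone 7 be isolated. Ozonolysis then gives, through the ozonide F4, the silylalkynyl keto aldehyde F5. The same Ni(cod)2/Me2Zn cyclization on this internal alkyne gives the vinylsilane alcohol F6 (CH3 cis and SiMe3 trans to C2). Protodesilylation with retention (cat. HI, wet benzene) gives 11.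

Step 7 is the third risk: LiN(i-Pr)2 may enolise the acetate as well as the ketone. The fallback changes the order so that no ester is present during enolisation; it sets out from 11 and comes back at 14. LiN(i-Pr)2 (2.2 equiv) and Me3SiCl give the bis-silyl derivative F7. Saegusa–Ito oxidation with Pd(OAc)2 in MeCN gives the silyl ether enone F8. Citric acid in MeOH frees the hydroxy enone F9. Mitsunobu inversion (AcOH, PPh3, DIAD) as in step 6 then gives 14.

**Further compounds**

F1 | step 10 | 2α-acetoxy-5β,6β-epoxy-1-[(Z)-ethylidene]-7α-isopropyl-trans-hydrindan-4-one | O=C1[C@@H]2C[C@H](OC(C)=O)/C(=C\C)[C@H]2[C@H](C(C)C)[C@H]3O[C@H]31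
F2 | step 10 | 2α-acetoxy-5β,6α-dihydroxy-1-[(Z)-ethylidene]-7α-isopropyl-trans-hydrindan-4-one | O=C1[C@@H]2C[C@H](OC(C)=O)/C(=C\C)[C@H]2[C@H](C(C)C)[C@H](O)[C@H]1O
F3 | step 10 | 5-O-[(2Z)-3-methylpent-2-enoyl] derivative of F2 (4-ketone, free 6α-OH) | O=C1[C@@H]2C[C@H](OC(C)=O)/C(=C\C)[C@H]2[C@H](C(C)C)[C@H](O)[C@H]1OC(=O)/C=C(/C)CC
F4 | step 5 | ozonide (1,2,4-trioxolane) of 7, both epimers at the trioxolane carbon | O=C1[C@H](CC2OCOO2)[C@@H](C#C[Si](C)(C)C)[C@H](C(C)C)CC1
F5 | step 5 | 2-[(1R,2S,3S)-6-oxo-3-(propan-2-yl)-2-[(trimethylsilyl)ethynyl]cyclohexyl]acetaldehyde | O=C1[C@H](CC=O)[C@@H](C#C[Si](C)(C)C)[C@H](C(C)C)CC1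
F6 | step 5 | 2β-hydroxy-7α-isopropyl-1-[1-(trimethylsilyl)ethylidene]-trans-hydrindan-4-one (CH3 cis, SiMe3 trans to C2) | O=C1[C@@H]2C[C@@H](O)/C(=C(\C)[Si](C)(C)C)[C@H]2[C@H](C(C)C)CC1
F7 | step 7 | bis(trimethylsilyl) derivative of 11 (C4=C5 silyl enol ether and 2β-silyl ether) | C1=C(O[Si](C)(C)C)[C@@H]2C[C@@H](O[Si](C)(C)C)/C(=C\C)[C@H]2[C@H](C(C)C)C1
F8 | step 7 | (1Z)-1-ethylidene-7α-isopropyl-2β-[(trimethylsilyl)oxy]-1,2,3,3a,7,7a-hexahydro-4H-inden-4-one (trans-fused C5=C6 enone) | O=C1[C@@H]2C[C@@H](O[Si](C)(C)C)/C(=C\C)[C@H]2[C@H](C(C)C)C=C1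
F9 | step 7 | (1Z,2R,3aR,7R,7aS)-1-ethylidene-2-hydroxy-7-(propan-2-yl)-1,2,3,3a,7,7a-hexahydro-4H-inden-4-one | O=C1[C@@H]2C[C@@H](O)/C(=C\C)[C@H]2[C@H](C(C)C)C=C1
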